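**Plan**
- The retrosynthesis first removes the protecting groups, then cuts two bonds of ring A at once: the C6–O diaryl ether bond and the C1–CO2H bond. This leads back to the C1–C6 aryne of ring A, the ring B phenoxide and CO2.
- The feature that allows this: the aryloxy group (C6) and the carboxyl group (C1) sit on neighbouring ring A carbons, and the C2 methoxy group next to C1 polarises an aryne spanning C1 and C6.
- Forward: ring A is built from 4-hydroxy-2-methoxybenzaldehyde into a 2-silylaryl triflate (steps 1–8), and the ring B phenol is made from creosol (steps 9–13).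
- The two fragments and CO2 are joined in step 14, then the benzyl and silyl groups are removed (steps 15–16). No ring is formed anywhere in the route.
- The single stereocenter, the S carbinol of the side chain, comes from a CBS reduction of the aryl isobutyl ketone (step 4) and is carried as a silyl ether to the end.

Key step: step 14

Remark on numbering: ring A is C1 (CO2H), C2 (OMe), C3 (side chain), C6 (OAr); ring B is C1′ (ether O), C2′ (OH), C4′ (Me), C6′ (CH2OH). TBS = tert-butyldimethylsilyl. The carbinol descriptor stays S in every intermediate because O > aryl > CH2 > H throughout.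

Assumption: the free benzylic carbinol of ring A (para to aryloxy, ortho to methoxy) is taken to ionise easily in acid. For that reason the ring B phenol is protected as a benzyl ether and the alcohols as silyl ethers, so that no acidic deprotection is needed.

Step 1
Reactants: 1 4-hydroxy-2-methoxybenzaldehyde
Product: 2 4-formyl-3-methoxyphenyl N,N-diethylcarbamate
Conditions: Et2NCOCl, K2CO3, MeCN, reflux
Reagents that add atoms: N,N-diethylcarbamoyl chloride, CCN(CC)C(Cl)=O
Why: O-carbamoylation of the phenoxide (acyl substitution); the diethylcarbamate masks the phenol through the organometallic steps and later serves as the directing group for ortho-metalation.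

Step 2
Reactants: 2 4-formyl-3-methoxyphenyl N,N-diethylcarbamate; 3 isobutylmagnesium bromide
Product: 4 rac-4-(1-hydroxy-3-methylbutyl)-3-methoxyphenyl N,N-diethylcarbamate
Conditions: THF, −78 to 0 °C; aq NH4Cl
Reagents that add atoms: none
Why: Grignard 1,2-addition to the aryl aldehyde at low temperature, where the diethylcarbamate is inert; the carbinol forms racemic and is erased in step 3.

Step 3
Reactants: 4 rac-4-(1-hydroxy-3-methylbutyl)-3-methoxyphenyl N,N-diethylcarbamate
Product: 5 3-methoxy-4-(3-methylbutanoyl)phenyl N,N-diethylcarbamate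
Conditions: Dess–Martin periodinane, CH2Cl2, rt
Reagents that add atoms: none
Why: Dess–Martin oxidation of the secondary benzylic alcohol to the aryl ketone under neutral conditions that leave the carbamate and the methyl ether untouched.

Step 4
Reactants: 5 3-methoxy-4-(3-methylbutanoyl)phenyl N,N-diethylcarbamate
Product: 6 4-[(1S)-1-hydroxy-3-methylbutyl]-3-methoxyphenyl N,N-diethylcarbamate
Conditions: (R)-2-methyl-CBS-oxazaborolidine (10 mol %), BH3·SMe2, THF, −20 °C; then MeOH
Reagents that add atoms: none
Why: Corey–Bakshi–Shibata reduction; with the aryl group as the large substituent, the (R)-oxazaborolidine–borane complex delivers hydride to the Re face of the ketone, which sets the S carbinol.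

Step 5
Reactants: 6 4-[(1S)-1-hydroxy-3-methylbutyl]-3-methoxyphenyl N,N-diethylcarbamate
Product: 7 4-[(1S)-1-(TBS-oxy)-3-methylbutyl]-3-methoxyphenyl N,N-diethylcarbamate
Conditions: TBSCl, imidazole, DMF, rt
Reagents that add atoms: tert-butyldimethylsilyl chloride, CC(C)(C)[Si](C)(C)Cl
Why: imidazole-promoted silylation of the secondary alcohol removes the acidic OH before the lithiation and keeps the benzylic carbinol from ionising in later steps.

Step 6
Reactants: 7 4-[(1S)-1-(TBS-oxy)-3-methylbutyl]-3-methoxyphenyl N,N-diethylcarbamate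
Product: 9 4-[(1S)-1-(TBS-oxy)-3-methylbutyl]-3-methoxy-2-(trimethylsilyl)phenyl N,N-diethylcarbamate, via aryllithium 8 (not isolated)
Conditions: s-BuLi, TMEDA, THF, −78 °C; TMSCl, −78 °C to rt
Reagents that add atoms: chlorotrimethylsilane, C[Si](C)(C)Cl
Why: Snieckus directed ortho-metalation; the ring position between the O-carbamate and the methoxy group is activated by both and is lithiated at −78 °C, and trapping with TMSCl at that temperature forestalls the anionic ortho-Fries shift and benzylic deprotonation.

Step 7
Reactants: 9 4-[(1S)-1-(TBS-oxy)-3-methylbutyl]-3-methoxy-2-(trimethylsilyl)phenyl N,N-diethylcarbamate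
Product: 10 4-[(1S)-1-(TBS-oxy)-3-methylbutyl]-3-methoxy-2-(trimethylsilyl)phenol
Conditions: LiAlH4, THF, 0 °C to rt; then Na2SO4·10H2O
Reagents that add atoms: none
Why: hydride reduction of the aryl carbamate releases the phenoxide, while the aryl–silicon bond and the alkyl silyl ether are inert to LiAlH4 in an aprotic medium.

Step 8
Reactants: 10 4-[(1S)-1-(TBS-oxy)-3-methylbutyl]-3-methoxy-2-(trimethylsilyl)phenol
Product: 11 4-[(1S)-1-(TBS-oxy)-3-methylbutyl]-3-methoxy-2-(trimethylsilyl)phenyl trifluoromethanesulfonate
Conditions: Tf2O, pyridine, CH2Cl2, 0 °C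
Reagents that add atoms: trifluoromethanesulfonic anhydride, O=S(=O)(OS(=O)(=O)C(F)(F)F)C(F)(F)F
Why: O-sulfonylation of the phenol, the standard last step towards a Kobayashi-type 2-silylaryl triflate.

Step 9
Reactants: 12 2-methoxy-4-methylphenol (creosol)
Product: 13 2-hydroxy-3-methoxy-5-methylbenzaldehyde
Conditions: MgCl2, Et3N, (CH2O)n, MeCN, reflux; aq HCl
Reagents that add atoms: paraformaldehyde (formaldehyde units), C=O
Why: magnesium-mediated ortho-formylation of a phenol (Casnati–Skattebøl); the magnesium phenoxide delivers formaldehyde to the only free ortho position of creosol.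

Step 10
Reactants: 13 2-hydroxy-3-methoxy-5-methylbenzaldehyde
Product: 14 2,3-dihydroxy-5-methylbenzaldehyde
Conditions: BBr3, CH2Cl2, −78 to 0 °C; H2O
Reagents that add atoms: none
Why: Lewis-acid cleavage of the aryl methyl ether with BBr3 gives the catechol, and the aldehyde is recovered on aqueous work-up.

Step 11
Reactants: 14 2,3-dihydroxy-5-methylbenzaldehyde
Product: 16 3-(benzyloxy)-2-hydroxy-5-methylbenzaldehyde, via disodium dianion 15 (not isolated)
Conditions: NaH (2.2 equiv), DMSO, rt; BnBr (1.0 equiv); aq HCl
Reagents that add atoms: benzyl bromide, BrCc1ccccc1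
Why: Williamson etherification of the dianion; the oxide next to the formyl group is conjugated with it and chelated, so the more nucleophilic outer oxide is benzylated.

Step 12
Reactants: 16 3-(benzyloxy)-2-hydroxy-5-methylbenzaldehyde
Product: 17 2-(benzyloxy)-6-(hydroxymethyl)-4-methylphenol
Conditions: NaBH4, MeOH, 0 °C
Reagents that add atoms: none
Why: borohydride reduction of the aryl aldehyde to the benzylic alcohol, with the phenol and the benzyl ether unaffected.

Step 13
Reactants: 17 2-(benzyloxy)-6-(hydroxymethyl)-4-methylphenol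
Product: 18 2-(benzyloxy)-6-[(TBS-oxy)methyl]-4-methylphenol
Conditions: TBSCl (1.05 equiv), imidazole, CH2Cl2, 0 °C
Reagents that add atoms: tert-butyldimethylsilyl chloride, CC(C)(C)[Si](C)(C)Cl
Why: selective silylation of the primary benzylic alcohol, which is far more accessible than the phenol flanked by two ortho substituents.

Step 14
Reactants: 11 4-[(1S)-1-(TBS-oxy)-3-methylbutyl]-3-methoxy-2-(trimethylsilyl)phenyl trifluoromethanesulfonate; 18 2-(benzyloxy)-6-[(TBS-oxy)methyl]-4-methylphenol; 19 carbon dioxide
Product: 23 6-{2-(benzyloxy)-6-[(TBS-oxy)methyl]-4-methylphenoxy}-3-[(1S)-1-(TBS-oxy)-3-methylbutyl]-2-methoxybenzoic acid, via potassium phenoxide 20 (not isolated), via aryne 21 (not isolated), via arylpotassium adduct 22 (not isolated)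
Conditions: 18 (1.5 equiv), KH, THF, 0 °C; 18-crown-6, KF, CO2 (1 atm); 11 added slowly, 0 °C to rt; cold dilute HCl to pH 3
Reagents that add atoms: none
Why: Proposed new method: fluoride attacks the trimethylsilyl group at C1 of 11 and triflate leaves from C6 to give aryne 21, the oxygen of phenoxide 20 adds to C6, and the C1 aryl anion 22 is carboxylated by dissolved CO2, so the C6–O and C1–CO2 bonds form in one operation. The closest known reaction types are the three-component coupling of arynes, amines and CO2 to anthranilic acids (KF/18-crown-6, THF) and the fluoride-promoted O-arylation of hindered phenols by arynes; new here is an anionic oxygen nucleophile combined with CO2 capture of the aryl anion. No ring closes and no stereocenter is formed; the S carbinol is remote from the reacting carbons and is carried unchanged as its silyl ether. The selectivity required is regiochemical and is secured by the C2 methoxy group, whose inductive pull distorts the aryne so that C6 is the more electrophilic terminus and the developing carbanion sits at C1 next to the C–O bond. Chemoselectivity rests on an aprotic medium in which the phenol is fully deprotonated by KH, so that CO2 is the only electrophile offered to 22, on slow addition of 11 to keep the aryne dilute, and on the reversible binding of CO2 by the di-ortho-substituted phenoxide.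

Step 15
Reactants: 23 6-{2-(benzyloxy)-6-[(TBS-oxy)methyl]-4-methylphenoxy}-3-[(1S)-1-(TBS-oxy)-3-methylbutyl]-2-methoxybenzoic acid
Product: 24 6-{2-hydroxy-6-[(TBS-oxy)methyl]-4-methylphenoxy}-3-[(1S)-1-(TBS-oxy)-3-methylbutyl]-2-methoxybenzoic acid
Conditions: H2 (1 atm), Pd/C, EtOAc, rt
Reagents that add atoms: none
Why: catalytic hydrogenolysis of the aryl benzyl ether in neutral ethyl acetate; both benzylic oxygens are still silyl ethers at this stage, so the benzylic C–O bonds should not be reduced.

Step 16
Reactants: 24 6-{2-hydroxy-6-[(TBS-oxy)methyl]-4-methylphenoxy}-3-[(1S)-1-(TBS-oxy)-3-methylbutyl]-2-methoxybenzoic acid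
Product: 25 3-[(1S)-1-hydroxy-3-methylbutyl]-6-[2-hydroxy-6-(hydroxymethyl)-4-methylphenoxy]-2-methoxybenzoic acid (CNP0221397.1)
Conditions: TBAF, THF, 0 °C to rt; cold dilute HCl to pH 4
Reagents that add atoms: none
Why: fluoride-induced desilylation of both silyl ethers under basic to neutral conditions, so the ionisable benzylic carbinol never meets strong acid and its S configuration should be retained.

**Compound list**

1 | 4-hydroxy-2-methoxybenzaldehyde | COc1cc(O)ccc1C=O | starting material
2 | 4-formyl-3-methoxyphenyl N,N-diethylcarbamate | CCN(CC)C(=O)Oc1ccc(C=O)c(OC)c1 | intermediate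
3 | isobutylmagnesium bromide | CC(C)C[Mg]Br | starting material
4 | rac-4-(1-hydroxy-3-methylbutyl)-3-methoxyphenyl N,N-diethylcarbamate | CCN(CC)C(=O)Oc1ccc(C(O)CC(C)C)c(OC)c1 | intermediate
5 | 3-methoxy-4-(3-methylbutanoyl)phenyl N,N-diethylcarbamate | CCN(CC)C(=O)Oc1ccc(C(=O)CC(C)C)c(OC)c1 | intermediate
6 | 4-[(1S)-1-hydroxy-3-methylbutyl]-3-methoxyphenyl N,N-diethylcarbamate | CCN(CC)C(=O)Oc1ccc([C@@H](O)CC(C)C)c(OC)c1 | intermediate
7 | 4-[(1S)-1-(TBS-oxy)-3-methylbutyl]-3-methoxyphenyl N,N-diethylcarbamate | CCN(CC)C(=O)Oc1ccc([C@@H](O[Si](C)(C)C(C)(C)C)CC(C)C)c(OC)c1 | intermediate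
8 | aryllithium from 7, lithium on the carbon between the carbamate and methoxy groups (not isolated) | CCN(CC)C(=O)Oc1ccc([C@@H](O[Si](C)(C)C(C)(C)C)CC(C)C)c(OC)c1[Li] | intermediate
9 | 4-[(1S)-1-(TBS-oxy)-3-methylbutyl]-3-methoxy-2-(trimethylsilyl)phenyl N,N-diethylcarbamate | CCN(CC)C(=O)Oc1ccc([C@@H](O[Si](C)(C)C(C)(C)C)CC(C)C)c(OC)c1[Si](C)(C)C | intermediate
10 | 4-[(1S)-1-(TBS-oxy)-3-methylbutyl]-3-methoxy-2-(trimethylsilyl)phenol | Oc1ccc([C@@H](O[Si](C)(C)C(C)(C)C)CC(C)C)c(OC)c1[Si](C)(C)C | intermediate
11 | 4-[(1S)-1-(TBS-oxy)-3-methylbutyl]-3-methoxy-2-(trimethylsilyl)phenyl trifluoromethanesulfonate | COc1c([C@@H](O[Si](C)(C)C(C)(C)C)CC(C)C)ccc(OS(=O)(=O)C(F)(F)F)c1[Si](C)(C)C | intermediate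
12 | 2-methoxy-4-methylphenol (creosol) | COc1cc(C)ccc1O | starting material
13 | 2-hydroxy-3-methoxy-5-methylbenzaldehyde | COc1cc(C)cc(C=O)c1O | intermediate
14 | 2,3-dihydroxy-5-methylbenzaldehyde | Cc1cc(O)c(O)c(C=O)c1 | intermediate
15 | disodium dianion of 14 (not isolated) | Cc1cc([O-])c([O-])c(C=O)c1.[Na+].[Na+] | intermediate
16 | 3-(benzyloxy)-2-hydroxy-5-methylbenzaldehyde | Cc1cc(OCc2ccccc2)c(O)c(C=O)c1 | intermediate
17 | 2-(benzyloxy)-6-(hydroxymethyl)-4-methylphenol | Cc1cc(OCc2ccccc2)c(O)c(CO)c1 | intermediate
18 | 2-(benzyloxy)-6-[(TBS-oxy)methyl]-4-methylphenol | Cc1cc(OCc2ccccc2)c(O)c(CO[Si](C)(C)C(C)(C)C)c1 | intermediate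
19 | carbon dioxide | O=C=O | starting material
20 | potassium phenoxide of 18 (not isolated) | Cc1cc(OCc2ccccc2)c([O-])c(CO[Si](C)(C)C(C)(C)C)c1.[K+] | intermediate
21 | ring A aryne, triple bond between C1 and C6, 3-methoxy-4-[(1S)-1-(TBS-oxy)-3-methylbutyl]benzyne (not isolated) | COC1=C([C@@H](O[Si](C)(C)C(C)(C)C)CC(C)C)C=CC#C1 | intermediate
22 | arylpotassium adduct, potassium at C1 of the diaryl ether (not isolated) | COc1c([C@@H](O[Si](C)(C)C(C)(C)C)CC(C)C)ccc(Oc2c(OCc3ccccc3)cc(C)cc2CO[Si](C)(C)C(C)(C)C)c1[K] | intermediate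
23 | 6-{2-(benzyloxy)-6-[(TBS-oxy)methyl]-4-methylphenoxy}-3-[(1S)-1-(TBS-oxy)-3-methylbutyl]-2-methoxybenzoic acid | COc1c([C@@H](O[Si](C)(C)C(C)(C)C)CC(C)C)ccc(Oc2c(OCc3ccccc3)cc(C)cc2CO[Si](C)(C)C(C)(C)C)c1C(=O)O | intermediate
24 | 6-{2-hydroxy-6-[(TBS-oxy)methyl]-4-methylphenoxy}-3-[(1S)-1-(TBS-oxy)-3-methylbutyl]-2-methoxybenzoic acid | COc1c([C@@H](O[Si](C)(C)C(C)(C)C)CC(C)C)ccc(Oc2c(O)cc(C)cc2CO[Si](C)(C)C(C)(C)C)c1C(=O)O | intermediate
25 | 3-[(1S)-1-hydroxy-3-methylbutyl]-6-[2-hydroxy-6-(hydroxymethyl)-4-methylphenoxy]-2-methoxybenzoic acid (CNP0221397.1) | COc1c([C@@H](O)CC(C)C)ccc(Oc2c(O)cc(C)cc2CO)c1C(=O)O | target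

**Step count and risks**

Total steps: 16. Longest linear sequence: 11 steps (steps 1–8, then 14, 15 and 16).

Step 14 (the proposed new method) is the riskiest. The phenoxide may be held back by CO2 as its aryl carbonate and add too slowly, so that fluoride or the carbonate oxygen adds to the aryne instead. The aryl anion may be protonated before it meets CO2, or a silyl ether may be lost to fluoride. The fallback uses known chemistry and sets out again from 11 and 18. The aryne is generated with CsF in MeCN at room temperature in the presence of the free phenol; this fluoride-promoted aryne O-arylation ends with protonation of the aryl anion and should give the diaryl ether bearing hydrogen at C1, F1. Its C1–H lies between the methoxy and aryloxy oxygens and is removed by s-BuLi/TMEDA in THF at −78 °C (directed ortho-metalation) to give the C1-lithiated diaryl ether F2. Quenching F2 with CO2 gas and acidifying comes back to the route at 23.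

Step 4 may suffer from poor facial discrimination between the ortho-methoxyaryl group and the branched isobutyl chain in the oxazaborolidine complex, which would give carbinol of low enantiomeric purity. The fallback sets out from aldehyde 2 and bypasses steps 2–4. Reagent-controlled Brown methallylation with (−)-Ipc2B(2-methylallyl), made from (−)-Ipc2BOMe of the (+)-α-pinene series and 2-methylallylmagnesium chloride, in Et2O at −78 °C with NaOH/H2O2 work-up, should give the S homoallylic alcohol 4-[(1S)-1-hydroxy-3-methylbut-3-en-1-yl]-3-methoxyphenyl N,N-diethylcarbamate F3. Hydrogenation of its 1,1-disubstituted alkene with H2 and RhCl(PPh3)3, a catalyst that does not cleave benzylic C–O bonds, comes back at 6.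

Step 11 may alkylate the inner oxygen or both oxygens of the catechol, which would scramble the ring B substitution pattern. The fallback sets out from 14. Exhaustive benzylation (BnBr, K2CO3, DMF) gives 2,3-bis(benzyloxy)-5-methylbenzaldehyde F4. MgBr2·OEt2 in toluene/Et2O at reflux then cleaves only the benzyl ether whose oxygen chelates magnesium together with the formyl oxygen, and the sequence comes back at 16.

**Further compounds**

F1 | step 14 | 1-{2-(benzyloxy)-6-[(TBS-oxy)methyl]-4-methylphenoxy}-4-[(1S)-1-(TBS-oxy)-3-methylbutyl]-3-methoxybenzene (23 without the carboxyl group) | COc1c([C@@H](O[Si](C)(C)C(C)(C)C)CC(C)C)ccc(Oc2c(OCc3ccccc3)cc(C)cc2CO[Si](C)(C)C(C)(C)C)c1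
F2 | step 14 | C1-lithio derivative of F1, lithium between the methoxy and aryloxy groups | COc1c([C@@H](O[Si](C)(C)C(C)(C)C)CC(C)C)ccc(Oc2c(OCc3ccccc3)cc(C)cc2CO[Si](C)(C)C(C)(C)C)c1[Li]
F3 | step 4 | 4-[(1S)-1-hydroxy-3-methylbut-3-en-1-yl]-3-methoxyphenyl N,N-diethylcarbamate | CCN(CC)C(=O)Oc1ccc([C@@H](O)CC(C)=C)c(OC)c1
F4 | step 11 | 2,3-bis(benzyloxy)-5-methylbenzaldehyde | Cc1cc(OCc2ccccc2)c(OCc3ccccc3)c(C=O)c1
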